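(The runs come from a simulation for substances that don't exist; noise was put on by code.)

The catalyst charge of the south-west run stood to that of the east run as 1.50, and at the first reading the product of the two runs stood in the ratio 1.45. So I began from a bench rule: with substrate and reagent charged alike, a flask's clock runs in proportion to its catalyst.

| flask | substrate | reagent | catalyst | time |
|---|---|---|---|---|
| east | 0.0800 M | 0.120 M | 0.00160 M |  |
| south-west | 0.0800 M | 0.120 M | 0.00240 M |  |
| north-west | 0.0400 M | 0.0800 M | 0.00160 M | 8.2 min |

- east run (time / min: [product] / M): 0.62: 0.00945; 1.9: 0.02509; 3.6: 0.03924; 5.7: 0.05093; 8.2: 0.06059
- south-west run (time / min: [product] / M): 0.62: 0.01369; 1.9: 0.03301; 3.6: 0.04973; 5.7: 0.06143; 8.2: 0.07003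

(readings scatter by 2 × 10⁻⁴ M)

* reaction order in [catalyst] at the outset, round the charge of the east run, defined at two percent of the substrate turned into product
* product in the north-west run at 8.2 min, as a share of the substrate charged
* which of these the readings show (the catalyst dies in pairs / the product ties up the catalyst / nothing beyond the main steps / the catalyst wakes slowly / the product speeds the reaction)

- Overall: substrate + reagent -> product, with catalyst as catalyst.
- Constant volume, constant temperature.
- What is held in complexes is read along with the free species.
- "The second partner" is reagent.
- An order is taken over about fifteen percent of the charge, up and down.

I tested the rule on the tail of the east run, where substrate, the limiting reagent, was running down. Over the last interval the east run gave a reading of 6.27 min. This tail time constant, the substrate remaining divided by the rate of its loss, is read as for a draining tank. The same reckoning on the south-west run gave 4.15 min, shorter by a factor of 1.51. That lay near the catalyst ratio, although the two tails were taken at different contents of the flask, so I took the order in catalyst to be about 1.02 as an estimate, and assumed the same at the outset.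

The north-west charge looked like a later moment of the east run. At 3.6 min the east run held 0.0408 M substrate and 0.0808 M reagent, close to the north-west charge. I therefore ran the east tail forward by that head start with my time constant and reckoned 73.2% of the north-west substrate turned.

The borrowing of the east tail stops at product. The east tail held 1.39 times as much product as the north-west substrate charge, and the north-west flask starts with none. Both runs tie product to substrate in the same way, so I could not read product's own effect from them, and I left that question open.

The forecast gave order 1 and 69%, below my figure, and chose "the product speeds the reaction", saying “so I tentatively blame product”.

The simulation gave order 0.99, 88.1%, and the verdict that the product ties up the catalyst.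

    catalyst + substrate → catalyst-substrate complex (579.0 L mol⁻¹ min⁻¹)
    catalyst-substrate complex + reagent → product + catalyst (121.8 L mol⁻¹ min⁻¹)
    catalyst + product ⇌ catalyst-product complex, settled at all times (54.00 L mol⁻¹)

The north-west flask ran ahead of my reckoning: product parks catalyst as catalyst-product complex, and my borrowed time constant had been measured amid more product than the north-west charge can make. The proof is the north-west run repeated without the parking, which reaches 98.5% against 88.1%. Taken as one exponential, the real north-west run has a time constant of 3.85 min, against 6.27 min borrowed from the east tail, and the run without parking has 1.96 min.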